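## Structural features

The target is a 5,7-dihydroxyflavone: benzo ring A is fused to 4-pyranone ring C, which carries phenyl ring B at C2. Ring A carbon C6, between the phenolic carbons C5 and C7, is bonded to C2' of an N-methylpiperidine. C2' is the only stereocentre and is R (N1' > aryl > C3' > H), so no neighbouring stereocentre and no relative configuration has to be controlled. C2' is benzylic to a phloroglucinol-type ring, flanked by two ortho oxygens, and bears the nitrogen; once nitrogen is protonated the C2'–N1' bond can ionise with help from an ortho or para oxygen, and reversible opening of this kind would racemise the compound. Other sensitive sites are the basic tertiary amine, which binds transition metals, and the 5-hydroxy-4-pyranone, which in hot acid can open and reclose on the other oxygen and so move the piperidine from C6 to C8. The real difficulty is to create C2' as one enantiomer at a di-ortho-substituted benzylic carbon, to keep it through ring construction and deprotection, and to fuse the pyranone so that the piperidine ends up at C6. With identical groups on O5 and O7 and the oxygen para to C6 free, the two ring A carbons ortho to that oxygen (the later C4a and C8) are equivalent, so annulation there can only give the 6-substituted flavone. The piperidine bond C4'–C5' lies on the far side of the ring from C2'; the key step closes the ring there by olefin metathesis after C2' has been set on an open chain, so no bond to the crowded, labile carbon is made or broken in the ring closure.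

## Logic of the disconnections

**20 ⇒ 19.** The last bonds broken are the two O–CH3 bonds on O5 and O7. Methyl ethers deny ring A the free ortho hydroxyls that would assist ionisation of C2'–N1' and would compete with the para oxygen in the annulation, and they survive every earlier reagent. The gain is a robust, locally symmetrical ring A throughout. The demand is a Lewis-acid ether cleavage run cold, with nitrogen tied up, so that neither C2' nor the pyranone is disturbed.

**19 ⇒ 18.** The C4–C4a bond is cut, opening ring C to an aryl enol-ether acid. The acyl carbon attacks a ring carbon that is ortho to the aryloxy oxygen and para to a methoxy group, and the two candidate carbons are equivalent, so there is no regiochemical choice. The gain is that the pyranone becomes a side chain held by one C–O bond. The forward Friedel–Crafts acylation must run near room temperature so that the protonated benzylic amine does not ionise.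

**18 ⇒ 15 + 16 (through 17).** The O1–C2 bond is cut, together with the ester C–O bond replaced on hydrolysis. Conjugate addition of the phenoxide to the alkynoate brings in C2, C3, C4 and ring B in one commercial piece, and it runs in base, where C2' is safest because nitrogen is not protonated. The demand is O-addition at the β-carbon and saponification without retro-addition.

**15 ⇒ 14.** This is a functional-group change: the benzyl group on the para oxygen and the C4'=C5' double bond are put back. One hydrogenation removes both, so no separate deprotection is needed. The demand is that the benzylic C2'–N1' bond is not hydrogenolysed and the alkene does not migrate towards C2' before it is reduced.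

**14 ⇒ 11 (through 12 and 13).** The C4'=C5' bond is cut. This is the ring bond remote from C2', so closure neither forms a bond at the crowded carbon nor needs conditions that threaten it. The ring becomes two allyl groups on a chiral amine, whose stereocentre can be made by imine chemistry. The demand is that the basic nitrogen is masked as its sulfonate salt and that dilution favours cyclisation over chain growth.

**11 ⇒ 10 + 6.** The N1'–C6' bond is cut. Allylation of a hindered secondary amine stops at the tertiary amine, so the diene is reached without a mixture of alkylation levels. The demand is only that quaternisation is avoided by limiting the alkylating agent.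

**10 ⇒ 9 ⇒ 8.** The N–S bond and the N–CH3 bond are cut in turn. Methylating nitrogen while it still carries the sulfinyl group allows exactly one alkylation, whereas a free primary amine would be hard to allylate or methylate only once. The gain is that the auxiliary doubles as the nitrogen protecting group. The demand is that S–N cleavage by acid is fast and cold, with brief acid contact.

**8 ⇒ 5 + 6 (through 7).** The C2'–C3' bond is cut; this step sets C2'. Addition of an allyl nucleophile to an N-sulfinyl aldimine gives an α-branched benzylic amine that already carries one of the two alkenes. The stereocentre then comes from an inexpensive auxiliary and an achiral aldehyde. The demand is facial control by the sulfinyl group despite two ortho methoxy groups that can also bind the metal.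

**5 ⇒ 3 + 4 and 3 ⇒ 1 + 2.** The C=N bond and the O–CH2Ph bond are cut. Condensation and O-alkylation lead back to commercial materials, and the benzyl group marks the oxygen that becomes O1. The demand is a dehydrating Lewis acid strong enough for a hindered, electron-rich aldehyde.

## Other disconnections considered

**Alternative 1:** The cut is through ring C at C3–C4 and O1–C2.
- **Forward step:** a trivalent rhodium catalyst such as [Cp*RhCl2]2 activates the formyl C–H of salicylaldehyde A2, the sulfoxonium ylide A3 is inserted as a carbene equivalent, and cyclodehydration gives flavone A1.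
- **In favour:** the pyranone forms in one near-neutral step, and the carbamate lowers the basicity of nitrogen.
- **Against:** A2 needs an extra ortho-formylation, its formyl group is flanked by a hydroxyl and a methoxy group, and the carbamate must later be exchanged for methyl in two steps because hydride reduction is ruled out by the pyranone. It also leaves open how C2' and the piperidine are made.
- **Comparison:** for ring C alone it is the better plan: one step instead of two and no strong acid near C2'. Regiochemical certainty is equal, since both rely on the equivalence of the two ortho carbons. Overall it is about two steps longer, uses a precious metal, and ends with the same ether cleavage.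

**Alternative 2:** The cut is at C2'–C3' and N1'–C6'.
- **Forward step:** N-aryl aldimine A5 and siloxydiene A6 combine under a chiral BINOL-derived phosphoric acid by Mannich addition and ring closure to give dihydropyridinone A4.
- **In favour:** ring and stereocentre arise in one catalytic step with no stoichiometric auxiliary, where the chosen plan needs steps 2, 3 and 7. On this count it is the better plan.
- **Against:** the imine carbon of A5 is shielded by two ortho methoxy groups and deactivated by three donor oxygens, so both rate and face discrimination are uncertain. A4 carries a ring ketone, an enaminone double bond and an N-aryl group that the target lacks; oxidative removal of the aryl group with (NH4)2Ce(NO3)6 would compete with oxidation of the trialkoxyarene. A4 is also a β-amino ketone that can open by retro-Mannich reaction and lose its configuration.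
- **Comparison:** bond formation occurs at the crowded carbon itself, not remote from it, and the clean-up after A4 would probably take more steps than the chosen plan needs to reach 15.

**Alternative 3:** The cut is at N1'–C2'.
- **Forward step:** racemic alcohol A8 loses water under a chiral phosphoric acid to give ortho-quinone methide A9, and the carbamate nitrogen adds to the methide carbon to close the piperidine as A7.
- **In favour:** it turns the lability of C2' into the bond-forming event, is stereoconvergent from a racemate, delivers a saturated ring, and the carbamate can be reduced to N-methyl in one step with LiAlH4. On these points it is equal to or better than the chosen plan.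
- **Against:** A7 has the ortho oxygens free and the para oxygen benzylated, the reverse of what annulation at the para oxygen needs, so three protecting-group steps would be required to avoid the 8-substituted flavone. A7 can also return to A9 under the same acid, so the enantiomeric purity could erode. Catalyst-controlled six-membered closures of carbamates onto such methides are less well supported than sulfinimine allylation.
- **Comparison:** the route to the piperidine is shorter, but the protecting-group exchange cancels the saving and the stereochemical outcome is less certain.

Key step: step 7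

Remark on the chemistry: compounds 1, 2, 4, 6 and 16 are taken as commercial, and the allylation in step 3 is assumed to follow the closed, sulfinyl-chelated chair usual for N-sulfinyl aldimines in ethereal solvent. C2' is R from 8 to 20, because the order N > aryl carbon > CH2 > H holds throughout.

## Route

Step 1
Reactants: 1 4-hydroxy-2,6-dimethoxybenzaldehyde; 2 benzyl bromide
Product: 3 4-(benzyloxy)-2,6-dimethoxybenzaldehyde
Conditions: K2CO3, DMF, rt
Reagents that add atoms: none
Why: Williamson ether synthesis on the only free phenol, which is para to the formyl group and therefore acidic; the benzyl group marks the oxygen that later becomes O1 and falls off in the hydrogenation of step 8.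

Step 2
Reactants: 3 4-(benzyloxy)-2,6-dimethoxybenzaldehyde; 4 (S)-2-methylpropane-2-sulfinamide
Product: 5 (S,E)-N-[4-(benzyloxy)-2,6-dimethoxybenzylidene]-2-methylpropane-2-sulfinamide
Conditions: Ti(OEt)4 (2 equiv), THF, 65 °C
Reagents that add atoms: none
Why: Lewis-acid-mediated imine condensation; Ti(OEt)4 activates the hindered, electron-rich aldehyde and takes up the water, and only the E-imine is expected next to the di-ortho-substituted ring.

Step 3
Reactants: 5 (S,E)-N-[4-(benzyloxy)-2,6-dimethoxybenzylidene]-2-methylpropane-2-sulfinamide; 6 allyl bromide
Product: 8 (S)-N-[(1R)-1-[4-(benzyloxy)-2,6-dimethoxyphenyl]but-3-en-1-yl]-2-methylpropane-2-sulfinamide, via allylzinc bromide 7 (not isolated)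
Conditions: Zn dust, THF, 0 °C to rt; sat. aq. NH4Cl
Reagents that add atoms: none
Why: Barbier-type allylation of an N-sulfinyl aldimine through a closed six-membered chair in which zinc is held by the sulfinyl oxygen and tert-butyl and aryl are equatorial, so the allyl group should reach the Re face of the imine carbon of the (S)-sulfinyl imine and make C2' R. The sulfinyl group offsets the poor electrophilicity of the trialkoxyaryl imine, and the minor sulfinamide, being a diastereomer, can be removed at this stage.

Step 4
Reactants: 8 (S)-N-[(1R)-1-[4-(benzyloxy)-2,6-dimethoxyphenyl]but-3-en-1-yl]-2-methylpropane-2-sulfinamide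
Product: 9 (S)-N-[(1R)-1-[4-(benzyloxy)-2,6-dimethoxyphenyl]but-3-en-1-yl]-N,2-dimethylpropane-2-sulfinamide
Conditions: LiN(SiMe3)2, THF, −20 °C; MeI, −20 °C to rt
Reagents that add atoms: iodomethane, CI
Why: N-alkylation of a sulfinamide anion; the N–H is by far the most acidic site, and the sulfinyl group allows only one methyl group to be introduced, which a free primary amine would not guarantee.

Step 5
Reactants: 9 (S)-N-[(1R)-1-[4-(benzyloxy)-2,6-dimethoxyphenyl]but-3-en-1-yl]-N,2-dimethylpropane-2-sulfinamide
Product: 10 (1R)-1-[4-(benzyloxy)-2,6-dimethoxyphenyl]-N-methylbut-3-en-1-amine hydrochloride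
Conditions: HCl (4 M in dioxane, 2.5 equiv), MeOH, 0 °C, 30 min; evaporation below 25 °C, trituration with t-BuOMe
Reagents that add atoms: hydrogen chloride, Cl
Why: Acidic cleavage of the S–N bond (chloride attacks protonated sulfur, methanol traps the sulfinyl chloride), which is fast at 0 °C; the product rests as a benzylic ammonium chloride, a salt type that is stable for trialkoxybenzylamines, and short, cold acid contact guards against ionisation at C2'.

Step 6
Reactants: 10 (1R)-1-[4-(benzyloxy)-2,6-dimethoxyphenyl]-N-methylbut-3-en-1-amine hydrochloride; 6 allyl bromide
Product: 11 (R)-N-allyl-1-[4-(benzyloxy)-2,6-dimethoxyphenyl]-N-methylbut-3-en-1-amine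
Conditions: K2CO3 (3 equiv), MeCN, 50 °C
Reagents that add atoms: none
Why: SN2 N-allylation of the secondary amine freed in the flask by carbonate; the hindered tertiary amine formed is a poor nucleophile, so quaternisation should not compete when about one equivalent of allyl bromide is used.

Step 7
Reactants: 11 (R)-N-allyl-1-[4-(benzyloxy)-2,6-dimethoxyphenyl]-N-methylbut-3-en-1-amine
Product: 14 (R)-2-[4-(benzyloxy)-2,6-dimethoxyphenyl]-1-methyl-1,2,3,6-tetrahydropyridine, via diene ammonium tosylate 12 (not isolated), via tetrahydropyridinium tosylate 13 (not isolated)
Conditions: p-TsOH·H2O (1.05 equiv), CH2Cl2, rt; second-generation Grubbs catalyst (H2IMes)(PCy3)Cl2Ru=CHPh (5 mol %), 0.01 M, 40 °C; aq. NaHCO3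
Reagents that add atoms: none
Why: Ring-closing olefin metathesis of an amine salt, the known route from diallylic and allyl-homoallyl amines to 1,2,3,6-tetrahydropyridines. After phosphine loss the ruthenium benzylidene exchanges with a terminal alkene, most probably the less hindered N-allyl group, to give a ruthenium alkylidene; this adds to the C-allyl alkene in an intramolecular [2+2] step, and cycloreversion of the ruthenacyclobutane releases the C4'=C5' bond and Ru=CH2, which carries the chain with loss of ethylene. The six-membered ring is therefore closed by intramolecular metathesis of two terminal alkenes, the ring size enforces a cis endocyclic alkene, and escape of ethylene drives the closure. No stereocentre is formed; C2', set in step 3, takes no part in bond making or breaking. Three selectivities are needed: the catalyst must not be bound by nitrogen, which one equivalent of sulfonic acid secures by converting the amine into 12; cyclisation must beat oligomerisation, which high dilution and the favourable ring size secure; and the double bond must not migrate, which the moderate temperature, short reaction time and the ammonium centre (an enamine cannot form from it) should secure. The acid is fully bound as an ion pair in a non-polar solvent, so C2'–N1' ionisation is not expected.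

Step 8
Reactants: 14 (R)-2-[4-(benzyloxy)-2,6-dimethoxyphenyl]-1-methyl-1,2,3,6-tetrahydropyridine
Product: 15 (R)-3,5-dimethoxy-4-(1-methylpiperidin-2-yl)phenol
Conditions: H2 (1 atm), Pd(OH)2/C, EtOH, rt
Reagents that add atoms: none
Why: Heterogeneous hydrogenation saturates the cis ring alkene and hydrogenolyses the aryl benzyl ether in one operation; the C2'–N1' bond is a hindered secondary ring bond whose arene is kept off the metal surface by two ortho methoxy groups, so it should survive at 1 atm and rt.

Step 9
Reactants: 15 (R)-3,5-dimethoxy-4-(1-methylpiperidin-2-yl)phenol; 16 ethyl 3-phenylprop-2-ynoate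
Product: 18 (Z)-3-{3,5-dimethoxy-4-[(2R)-1-methylpiperidin-2-yl]phenoxy}-3-phenylprop-2-enoic acid, via aryloxycinnamate ethyl ester 17 (not isolated)
Conditions: K2CO3, DMF, 80 °C; then 2 M aq. NaOH, EtOH, 50 °C; AcOH to pH 6–7
Reagents that add atoms: sodium hydroxide, [Na+].[OH-]
Why: Base-mediated oxa-Michael addition of the phenoxide to the β-carbon of the alkynoate, followed by saponification in the same flask; the medium stays basic, so nitrogen is not protonated and C2' cannot ionise. The Z-acid is the isomer that cyclises, and any E-isomer should equilibrate under the acid of step 10.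

Step 10
Reactants: 18 (Z)-3-{3,5-dimethoxy-4-[(2R)-1-methylpiperidin-2-yl]phenoxy}-3-phenylprop-2-enoic acid
Product: 19 (R)-5,7-dimethoxy-6-(1-methylpiperidin-2-yl)-2-phenyl-4H-chromen-4-one
Conditions: P2O5/MeSO3H (1:10 w/w), rt to 40 °C; ice, aq. NH3 to pH 9
Reagents that add atoms: none
Why: Intramolecular Friedel–Crafts acylation: the activated acid attacks the ring carbon ortho to the aryloxy oxygen and para to a methoxy group (the two ortho carbons are equivalent) and closes ring C as the 4-pyranone; the strongly activated ring allows a mild temperature, and nitrogen stays protonated throughout.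

Step 11
Reactants: 19 (R)-5,7-dimethoxy-6-(1-methylpiperidin-2-yl)-2-phenyl-4H-chromen-4-one
Product: 20 (R)-5,7-dihydroxy-6-(1-methylpiperidin-2-yl)-2-phenyl-4H-chromen-4-one
Conditions: BBr3 (6 equiv), CH2Cl2, −78 °C to rt; MeOH, 0 °C; aq. NaHCO3 to pH 8
Reagents that add atoms: none
Why: Lewis-acid ether cleavage: BBr3 binds each methoxy oxygen and bromide removes the methyl group by SN2 (the C5 ether is helped by chelation to the C4 carbonyl), and methanolysis of the borates frees both phenols; nitrogen is held as its boron adduct or hydrobromide, and the low temperature protects C2' and the pyranone.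

## Compound list

1 | 4-hydroxy-2,6-dimethoxybenzaldehyde | COc1cc(O)cc(OC)c1C=O | starting material
2 | benzyl bromide | BrCc1ccccc1 | starting material
3 | 4-(benzyloxy)-2,6-dimethoxybenzaldehyde | COc1cc(OCc2ccccc2)cc(OC)c1C=O | intermediate
4 | (S)-2-methylpropane-2-sulfinamide | CC(C)(C)[S@](=O)N | starting material
5 | (S,E)-N-[4-(benzyloxy)-2,6-dimethoxybenzylidene]-2-methylpropane-2-sulfinamide | CC(C)(C)[S@](=O)/N=C/c1c(OC)cc(OCc2ccccc2)cc1OC | intermediate
6 | allyl bromide | C=CCBr | starting material
7 | allylzinc bromide (not isolated) | C=CC[Zn]Br | intermediate
8 | (S)-N-[(1R)-1-[4-(benzyloxy)-2,6-dimethoxyphenyl]but-3-en-1-yl]-2-methylpropane-2-sulfinamide | CC(C)(C)[S@](=O)N[C@H](CC=C)c1c(OC)cc(OCc2ccccc2)cc1OC | intermediate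
9 | (S)-N-[(1R)-1-[4-(benzyloxy)-2,6-dimethoxyphenyl]but-3-en-1-yl]-N,2-dimethylpropane-2-sulfinamide | CC(C)(C)[S@](=O)N(C)[C@H](CC=C)c1c(OC)cc(OCc2ccccc2)cc1OC | intermediate
10 | (1R)-1-[4-(benzyloxy)-2,6-dimethoxyphenyl]-N-methylbut-3-en-1-amine hydrochloride | C[NH2+][C@H](CC=C)c1c(OC)cc(OCc2ccccc2)cc1OC.[Cl-] | intermediate
11 | (R)-N-allyl-1-[4-(benzyloxy)-2,6-dimethoxyphenyl]-N-methylbut-3-en-1-amine | C=CCN(C)[C@H](CC=C)c1c(OC)cc(OCc2ccccc2)cc1OC | intermediate
12 | (R)-N-allyl-1-[4-(benzyloxy)-2,6-dimethoxyphenyl]-N-methylbut-3-en-1-aminium 4-methylbenzenesulfonate (not isolated) | C=CC[NH+](C)[C@H](CC=C)c1c(OC)cc(OCc2ccccc2)cc1OC.Cc1ccc(cc1)S(=O)(=O)[O-] | intermediate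
13 | (R)-2-[4-(benzyloxy)-2,6-dimethoxyphenyl]-1-methyl-1,2,3,6-tetrahydropyridinium 4-methylbenzenesulfonate (not isolated) | C[NH+]1CC=CC[C@@H]1c1c(OC)cc(OCc2ccccc2)cc1OC.Cc1ccc(cc1)S(=O)(=O)[O-] | intermediate
14 | (R)-2-[4-(benzyloxy)-2,6-dimethoxyphenyl]-1-methyl-1,2,3,6-tetrahydropyridine | CN1CC=CC[C@@H]1c1c(OC)cc(OCc2ccccc2)cc1OC | intermediate
15 | (R)-3,5-dimethoxy-4-(1-methylpiperidin-2-yl)phenol | CN1CCCC[C@@H]1c1c(OC)cc(O)cc1OC | intermediate
16 | ethyl 3-phenylprop-2-ynoate | CCOC(=O)C#Cc1ccccc1 | starting material
17 | ethyl (Z)-3-{3,5-dimethoxy-4-[(2R)-1-methylpiperidin-2-yl]phenoxy}-3-phenylprop-2-enoate (not isolated) | CCOC(=O)/C=C(\Oc1cc(OC)c(c(OC)c1)[C@H]1CCCCN1C)c1ccccc1 | intermediate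
18 | (Z)-3-{3,5-dimethoxy-4-[(2R)-1-methylpiperidin-2-yl]phenoxy}-3-phenylprop-2-enoic acid | OC(=O)/C=C(\Oc1cc(OC)c(c(OC)c1)[C@H]1CCCCN1C)c1ccccc1 | intermediate
19 | (R)-5,7-dimethoxy-6-(1-methylpiperidin-2-yl)-2-phenyl-4H-chromen-4-one | CN1CCCC[C@@H]1c1c(OC)cc2oc(-c3ccccc3)cc(=O)c2c1OC | intermediate
20 | (R)-5,7-dihydroxy-6-(1-methylpiperidin-2-yl)-2-phenyl-4H-chromen-4-one | CN1CCCC[C@@H]1c1c(O)cc2oc(-c3ccccc3)cc(=O)c2c1O | target

## Step count and least certain steps

Total step count: 11. Longest linear sequence: 11 steps (1 to 20); compounds 2, 4, 6 and 16 enter as purchased reagents.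

**Step 7 (key step).** The likely failures are catalyst deactivation by traces of unprotonated amine, chain growth by intermolecular metathesis if the solution is too concentrated, and ruthenium-hydride-mediated double-bond migration on prolonged heating. The fallback keeps the same ring closure but makes nitrogen non-basic by acylation at sulfur. Setting out from 8, N-allylation (LiN(SiMe3)2, allyl bromide 6, DMF) should give the N-allyl-N-sulfinyl diene F1. Metathesis with the same ruthenium catalyst, without acid, should give the N-sulfinyl tetrahydropyridine F2, and HCl in MeOH at 0 °C followed by base should give the secondary amine F3. Reductive methylation (aqueous CH2O, NaBH(OAc)3) rejoins the route at 14.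

**Step 3.** The likely failures are poor facial selectivity, because an ortho methoxy oxygen can compete with the sulfinyl oxygen for zinc and open a second transition state, and slow addition to the twisted, deactivated imine. The fallback gives up auxiliary control for a classical resolution. Setting out from 3, condensation with methylamine should give the N-methyl aldimine F4, and allylmagnesium bromide (C3H5MgBr, THF, 0 °C) the racemic secondary amine F5. Crystallisation with the mandelic acid enantiomer chosen so that the wanted salt is the less soluble should give the (R)-ammonium mandelate F6. F6 is used in place of 10 under the conditions of step 6 and rejoins the route at 11.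

**Step 8.** The likely failures are hydrogenolysis of the benzylic C2'–N1' bond with ring opening, palladium-mediated migration of the double bond to C2'=C3' before reduction (which would erase the stereocentre), and slow debenzylation because the amine occupies the catalyst surface. The fallback uses no metal surface. Setting out from 14, diimide generated from 2-nitrobenzenesulfonyl hydrazide and Et3N should reduce the alkene to the saturated benzyl ether F7. BCl3 with pentamethylbenzene in CH2Cl2 at −78 °C should then remove the benzyl group and rejoin the route at 15.

**Step 10.** The likely failures are ionisation of the protonated C2'–N1' bond in the strongly acidic medium (racemisation), acid cleavage of the enol ether before acylation, and acylation of ring B from the E-acid. The fallback builds ring C without acid and replaces steps 9 and 10. Setting out from 15, ortho-formylation (MgCl2, Et3N, paraformaldehyde, MeCN) should give the salicylaldehyde F8. Lithium phenylacetylide (PhC≡CLi, 2.2 equiv, THF) should give the propargylic alcohol F9, and MnO2 in CH2Cl2 the ortho-hydroxyaryl ynone F10. Amine-promoted 6-endo-dig oxa-Michael closure (Et2NH, EtOH) rejoins the route at 19.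

**Step 11.** The likely failures are incomplete cleavage of the C7 ether (no carbonyl assistance, and flanked by the C6 substituent), loss of configuration by C2'–N1' ionisation once the ortho phenols are free in the presence of HBr, and acid-induced opening and reclosure of the pyranone that would move the piperidine to C8 (Wessely–Moser-type rearrangement). The fallback separates the two ethers and removes the second one in base. Setting out from 19, AlCl3 in MeCN at rt should cleave only the chelated C5 ether to give the 5-hydroxy-7-methoxyflavone F11. NaSEt in DMF at 100 °C should then remove the C7 methyl group by SN2 at carbon, with nitrogen unprotonated, and rejoin the route at 20.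

## Further compounds

F1 | step 7 | (S)-N-allyl-N-[(1R)-1-[4-(benzyloxy)-2,6-dimethoxyphenyl]but-3-en-1-yl]-2-methylpropane-2-sulfinamide | CC(C)(C)[S@](=O)N(CC=C)[C@H](CC=C)c1c(OC)cc(OCc2ccccc2)cc1OC
F2 | step 7 | (2R)-2-[4-(benzyloxy)-2,6-dimethoxyphenyl]-1-[(S)-tert-butylsulfinyl]-1,2,3,6-tetrahydropyridine | CC(C)(C)[S@](=O)N1CC=CC[C@@H]1c1c(OC)cc(OCc2ccccc2)cc1OC
F3 | step 7 | (R)-2-[4-(benzyloxy)-2,6-dimethoxyphenyl]-1,2,3,6-tetrahydropyridine | N1CC=CC[C@@H]1c1c(OC)cc(OCc2ccccc2)cc1OC
F4 | step 3 | (E)-1-[4-(benzyloxy)-2,6-dimethoxyphenyl]-N-methylmethanimine | C/N=C/c1c(OC)cc(OCc2ccccc2)cc1OC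
F5 | step 3 | rac-1-[4-(benzyloxy)-2,6-dimethoxyphenyl]-N-methylbut-3-en-1-amine | CNC(CC=C)c1c(OC)cc(OCc2ccccc2)cc1OC
F6 | step 3 | (1R)-1-[4-(benzyloxy)-2,6-dimethoxyphenyl]-N-methylbut-3-en-1-aminium mandelate (single stereoisomer; configuration of the anion not encoded in the SMILES) | C[NH2+][C@H](CC=C)c1c(OC)cc(OCc2ccccc2)cc1OC.OC(C([O-])=O)c1ccccc1
F7 | step 8 | (R)-2-[4-(benzyloxy)-2,6-dimethoxyphenyl]-1-methylpiperidine | CN1CCCC[C@@H]1c1c(OC)cc(OCc2ccccc2)cc1OC
F8 | step 10 | 6-hydroxy-2,4-dimethoxy-3-[(2R)-1-methylpiperidin-2-yl]benzaldehyde | CN1CCCC[C@@H]1c1c(OC)cc(O)c(C=O)c1OC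
F9 | step 10 | 1-{6-hydroxy-2,4-dimethoxy-3-[(2R)-1-methylpiperidin-2-yl]phenyl}-3-phenylprop-2-yn-1-ol (mixture of carbinol epimers) | CN1CCCC[C@@H]1c1c(OC)cc(O)c(C(O)C#Cc2ccccc2)c1OC
F10 | step 10 | 1-{6-hydroxy-2,4-dimethoxy-3-[(2R)-1-methylpiperidin-2-yl]phenyl}-3-phenylprop-2-yn-1-one | CN1CCCC[C@@H]1c1c(OC)cc(O)c(C(=O)C#Cc2ccccc2)c1OC
F11 | step 11 | (R)-5-hydroxy-7-methoxy-6-(1-methylpiperidin-2-yl)-2-phenyl-4H-chromen-4-one | CN1CCCC[C@@H]1c1c(OC)cc2oc(-c3ccccc3)cc(=O)c2c1O
A1 | alternative 1 | tert-butyl (R)-2-(5,7-dimethoxy-4-oxo-2-phenyl-4H-chromen-6-yl)piperidine-1-carboxylate | CC(C)(C)OC(=O)N1CCCC[C@@H]1c1c(OC)cc2oc(-c3ccccc3)cc(=O)c2c1OC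
A2 | alternative 1 | tert-butyl (R)-2-(3-formyl-4-hydroxy-2,6-dimethoxyphenyl)piperidine-1-carboxylate | CC(C)(C)OC(=O)N1CCCC[C@@H]1c1c(OC)cc(O)c(C=O)c1OC
A3 | alternative 1 | 2-[dimethyl(oxo)-λ6-sulfanylidene]-1-phenylethan-1-one | CS(C)(=O)=CC(=O)c1ccccc1
A4 | alternative 2 | (R)-2-[2,6-dimethoxy-4-(triisopropylsilyloxy)phenyl]-1-(4-methoxyphenyl)-2,3-dihydropyridin-4(1H)-one | COc1ccc(cc1)N1C=CC(=O)C[C@@H]1c1c(OC)cc(O[Si](C(C)C)(C(C)C)C(C)C)cc1OC
A5 | alternative 2 | (E)-1-[2,6-dimethoxy-4-(triisopropylsilyloxy)phenyl]-N-(4-methoxyphenyl)methanimine | COc1ccc(cc1)/N=C/c1c(OC)cc(O[Si](C(C)C)(C(C)C)C(C)C)cc1OC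
A6 | alternative 2 | (E)-1-methoxy-3-(trimethylsilyloxy)buta-1,3-diene | CO/C=C/C(=C)O[Si](C)(C)C
A7 | alternative 3 | methyl (R)-2-(4-benzyloxy-2,6-dihydroxyphenyl)piperidine-1-carboxylate | COC(=O)N1CCCC[C@@H]1c1c(O)cc(OCc2ccccc2)cc1O
A8 | alternative 3 | methyl N-[5-(4-benzyloxy-2,6-dihydroxyphenyl)-5-hydroxypentyl]carbamate (racemic) | COC(=O)NCCCCC(O)c1c(O)cc(OCc2ccccc2)cc1O
A9 | alternative 3 | methyl N-[5-(4-benzyloxy-2-hydroxy-6-oxocyclohexa-2,4-dien-1-ylidene)pentyl]carbamate | COC(=O)NCCCCC=C1C(=O)C=C(OCc2ccccc2)C=C1O
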